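**Retrosynthetic overview**
1. The target is opened, after removal of three benzyl and two silyl groups, at the C3–CH2(ring B) bond: lactone-enolate alkylation trans to the C4 substituent, leaving an (R)-4-(arylmethyl)butanolide.
2. Key disconnection: the lactone O1–C5 bond, made by a strain-releasing, catalyst-controlled Baeyer–Villiger ring expansion of a 3-(arylmethyl)cyclobutanone. Enabling feature: without the C3 benzyl group, lactone C4 lies between two ring CH2 groups (C3 and C5) that differ only by O1, so deleting O1 and joining C5 to C2 gives a four-membered ketone with a mirror plane through C=O and C4.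
3. The cyclobutanone comes from the allyl group of a eugenol-derived ring A by dichloroketene [2+2] cycloaddition and dechlorination.
4. The (1R,2R)-1,3-diol side chain is set earlier by an auxiliary-controlled anti-aldol between the ring A arylacetyl oxazolidinone and O-benzylvanillin (ring C), then reduction. The arylacetic acid comes from eugenol by ortho-bromination, O-benzylation and palladium-catalysed zinc-enolate arylation.
5. Ring order: temporary cyclobutanone (step 9), then the butanolide by ring expansion (step 11); the three arenes are bought.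

Key step: step 11

Assumption: the magnesium-catalysed aldol of the arylacetyl imide is taken to show the same chelated-enolate facial preference as N-propionyl imides, which is why the (R)-configured auxiliary is chosen.

**Step 1**
Reactants: 1 eugenol (4-allyl-2-methoxyphenol)
Product: 2 4-allyl-2-bromo-6-methoxyphenol
Conditions: NBS (1.0 equiv), i-Pr2NH (10 mol %), CH2Cl2, 0 °C
Reagents that add atoms: N-bromosuccinimide, O=C1CCC(=O)N1Br
Why: Amine-catalysed electrophilic aromatic bromination of a free phenol should deliver bromine to the only open position ortho to the hydroxyl (para is blocked by the allyl group) faster than it adds to the isolated alkene.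

**Step 2**
Reactants: 2 4-allyl-2-bromo-6-methoxyphenol
Product: 3 5-allyl-2-(benzyloxy)-1-bromo-3-methoxybenzene
Conditions: BnBr, K2CO3, DMF, rt
Reagents that add atoms: benzyl bromide, BrCc1ccccc1
Why: Williamson ether synthesis on the phenoxide should proceed cleanly and masks the phenol for all later basic and organometallic steps.

**Step 3**
Reactants: 3 5-allyl-2-(benzyloxy)-1-bromo-3-methoxybenzene
Product: 4 tert-butyl 2-[5-allyl-2-(benzyloxy)-3-methoxyphenyl]acetate
Conditions: BrZnCH2CO2t-Bu (1.3 equiv), Pd(dba)2 (2 mol %), P(t-Bu)3 (2 mol %), THF, rt to 40 °C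
Reagents that add atoms: tert-butyl (bromozincio)acetate, CC(C)(C)OC(=O)C[Zn]Br
Why: Palladium-catalysed α-arylation of a Reformatsky zinc enolate (Negishi-type coupling) should work because the neutral zinc enolate tolerates the allyl and benzyl ether groups and the bulky electron-rich phosphine allows oxidative addition of zerovalent palladium into the hindered, electron-rich C–Br bond.

**Step 4**
Reactants: 4 tert-butyl 2-[5-allyl-2-(benzyloxy)-3-methoxyphenyl]acetate
Product: 5 2-[5-allyl-2-(benzyloxy)-3-methoxyphenyl]acetic acid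
Conditions: CF3CO2H, CH2Cl2, 0 °C to rt
Reagents that add atoms: none
Why: Acidolysis of the tert-butyl ester through the tert-butyl cation should free the acid while the aryl benzyl ether and the terminal alkene persist at this acidity.

**Step 5**
Reactants: 5 2-[5-allyl-2-(benzyloxy)-3-methoxyphenyl]acetic acid; 6 (R)-4-benzyloxazolidin-2-one
Product: 8 (R)-3-{2-[5-allyl-2-(benzyloxy)-3-methoxyphenyl]acetyl}-4-benzyloxazolidin-2-one, via mixed pivalic anhydride 7 (not isolated)
Conditions: t-BuCOCl, Et3N, THF, −20 °C; then LiCl, 6, −20 °C to rt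
Reagents that add atoms: none
Why: N-Acylation of the oxazolidinone by a mixed anhydride under LiCl/Et3N activation should give the imide, since the hindered pivaloyl carbonyl directs attack to the arylacetyl carbonyl.

**Step 6**
Reactants: 8 (R)-3-{2-[5-allyl-2-(benzyloxy)-3-methoxyphenyl]acetyl}-4-benzyloxazolidin-2-one; 9 4-(benzyloxy)-3-methoxybenzaldehyde
Product: 11 (R)-3-{(2S,3R)-2-[5-allyl-2-(benzyloxy)-3-methoxyphenyl]-3-[4-(benzyloxy)-3-methoxyphenyl]-3-hydroxypropanoyl}-4-benzyloxazolidin-2-one, via O-trimethylsilyl aldol adduct 10 (not isolated)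
Conditions: MgCl2 (20 mol %), Et3N, Me3SiCl, EtOAc, rt; then 1 M HCl, THF, 0 °C
Reagents that add atoms: none
Why: In this magnesium-halide-catalysed direct anti-aldol reaction (soft enolisation), the magnesium-chelated Z-enolate should be attacked on the face away from the auxiliary benzyl group through a boat-like transition state, which sets C2 as S and C3 as R in an anti relationship, and silyl trapping of the aldolate should prevent retro-aldol equilibration.

**Step 7**
Reactants: 11 the anti-aldol imide
Product: 12 (1R,2R)-2-[5-allyl-2-(benzyloxy)-3-methoxyphenyl]-1-[4-(benzyloxy)-3-methoxyphenyl]propane-1,3-diol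
Conditions: LiBH4, MeOH (1 equiv), THF, 0 °C
Reagents that add atoms: none
Why: Reductive cleavage of the N-acyl oxazolidinone by borohydride attack at the exocyclic carbonyl should give the primary alcohol and the recoverable auxiliary without touching either stereocentre (the 2S centre becomes 2R only through the change in substituent priorities).

**Step 8**
Reactants: 12 the (1R,2R)-diol
Product: 13 5-allyl-2-(benzyloxy)-1-{(1R,2R)-1,3-bis(tert-butyldimethylsilyloxy)-1-[4-(benzyloxy)-3-methoxyphenyl]propan-2-yl}-3-methoxybenzene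
Conditions: t-BuMe2SiOTf (2.5 equiv), 2,6-lutidine, CH2Cl2, 0 °C
Reagents that add atoms: tert-butyldimethylsilyl trifluoromethanesulfonate, CC(C)(C)[Si](C)(C)OS(=O)(=O)C(F)(F)F
Why: Silylation with the silyl triflate should cap both the primary and the hindered benzylic hydroxyl, so that they survive ketene, peracid and enolate chemistry and can be removed later with fluoride without acid at the benzylic carbon.

**Step 9**
Reactants: 13 the bis-silyl allylarene
Product: 14 2,2-dichloro-3-{3-[(1R,2R)-1,3-bis(tert-butyldimethylsilyloxy)-1-(4-benzyloxy-3-methoxyphenyl)propan-2-yl]-4-benzyloxy-5-methoxybenzyl}cyclobutan-1-one (both epimers at the ring CH)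
Conditions: Cl3CCOCl, Zn–Cu couple, DME, Et2O, rt, ultrasound
Reagents that add atoms: trichloroacetyl chloride, ClC(=O)C(Cl)(Cl)Cl
Why: Dichloroketene generated by zinc dechlorination should undergo [2+2] cycloaddition with the terminal alkene with the usual regiochemistry (substituted alkene carbon next to CCl2); the new ring stereocentre is not controlled and disappears in step 10.

**Step 10**
Reactants: 14 the dichlorocyclobutanone
Product: 15 3-{3-[(1R,2R)-1,3-bis(tert-butyldimethylsilyloxy)-1-(4-benzyloxy-3-methoxyphenyl)propan-2-yl]-4-benzyloxy-5-methoxybenzyl}cyclobutan-1-one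
Conditions: Zn, NH4Cl, MeOH, rt
Reagents that add atoms: none
Why: Zinc reduction of the α,α-dichloro ketone through zinc enolates should remove both chlorines under near-neutral conditions that spare silyl and benzyl ethers, leaving a ketone whose two α-methylenes are constitutionally identical.

**Step 11**
Reactants: 15 the 3-(arylmethyl)cyclobutanone
Product: 17 (R)-4-{3-[(1R,2R)-1,3-bis(tert-butyldimethylsilyloxy)-1-(4-benzyloxy-3-methoxyphenyl)propan-2-yl]-4-benzyloxy-5-methoxybenzyl}dihydrofuran-2(3H)-one, via Criegee adduct 16 (not isolated)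
Conditions: Sc(OTf)3 (5 mol %), C2-symmetric proline-derived chiral N,N'-dioxide bis(2,6-diisopropylanilide) ligand (5 mol %, antipode chosen for 4R on a 3-benzylcyclobutanone model), m-chloroperbenzoic acid (1.2 equiv), EtOAc, −20 °C
Reagents that add atoms: m-chloroperbenzoic acid, OOC(=O)c1cccc(Cl)c1
Why: The peracid adds to the strained ketone, whose carbonyl is bound to the chiral trivalent scandium complex, to give Criegee adduct 16, and an antiperiplanar 1,2-shift of one ring CH2 from carbon to oxygen with loss of m-chlorobenzoate forms the O–CH2 bond. The closest known reaction type is the catalytic asymmetric Baeyer–Villiger desymmetrisation of prochiral 3-substituted cyclobutanones to 4-substituted butanolides, which includes 3-benzyl cases. The five-membered lactone is closed by ring enlargement from four to five atoms (migration of a ring carbon to the inserted oxygen), not by an exo or endo cyclisation, and release of cyclobutanone ring strain should make it fast at low temperature. The one new stereocentre, lactone C4, is set by the catalyst, which decides which of the two α-methylenes migrates; because these are constitutionally identical there is no regiochemical issue, and the remote (1R,2R) side chain is not expected to bias the choice. The step needs group selectivity between the two α-methylenes and chemoselectivity for the ketone over three electron-rich arenes; the local mirror symmetry of the ring (its C3 carries H and a single arylmethyl arm) and the high electrophilicity of the four-ring carbonyl secure these.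

**Step 12**
Reactants: 18 [4-(benzyloxy)-3-methoxyphenyl]methanol
Product: 19 1-(benzyloxy)-4-(bromomethyl)-2-methoxybenzene
Conditions: PBr3, Et2O, 0 °C
Reagents that add atoms: phosphorus tribromide, BrP(Br)Br
Why: Conversion of the benzylic alcohol to the bromide through its phosphite ester (SN2 by bromide) should give the ring B electrophile, which is used directly.

**Step 13**
Reactants: 17 the (R)-4-(arylmethyl)butanolide; 19 1-(benzyloxy)-4-(bromomethyl)-2-methoxybenzene
Product: 21 (3R,4R)-3-(4-benzyloxy-3-methoxybenzyl)-4-{3-[(1R,2R)-1,3-bis(tert-butyldimethylsilyloxy)-1-(4-benzyloxy-3-methoxyphenyl)propan-2-yl]-4-benzyloxy-5-methoxybenzyl}dihydrofuran-2(3H)-one, via lithium lactone enolate 20 (not isolated)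
Conditions: LiN(SiMe3)2, THF, −78 °C; then 19, DMPU, −78 to −40 °C
Reagents that add atoms: none
Why: In this lactone-enolate alkylation the benzylic bromide should approach the planar enolate on the face opposite the C4 arylmethyl group, setting C3 as R (trans to C4), as is general for 4-substituted butanolides.

**Step 14**
Reactants: 21 the fully protected lactone
Product: 22 (3R,4R)-3-(4-benzyloxy-3-methoxybenzyl)-4-{4-benzyloxy-3-[(1R,2R)-1-(4-benzyloxy-3-methoxyphenyl)-1,3-dihydroxypropan-2-yl]-5-methoxybenzyl}dihydrofuran-2(3H)-one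
Conditions: Bu4NF, AcOH, THF, rt
Reagents that add atoms: none
Why: Fluoride-driven desilylation buffered with acetic acid should free both hydroxyls without base-induced epimerisation at C3 or lactone opening, and without acid that could ionise the electron-rich benzylic carbinol.

**Step 15**
Reactants: 22 the tri-O-benzyl diol lactone
Product: 23 (3R,4R)-3-(4-hydroxy-3-methoxybenzyl)-4-{4-hydroxy-3-[(1R,2R)-1,3-dihydroxy-1-(4-hydroxy-3-methoxyphenyl)propan-2-yl]-5-methoxybenzyl}dihydrofuran-2(3H)-one (CNP0109231.2)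
Conditions: H2 (1 atm), Pd/C, EtOAc–EtOH, rt
Reagents that add atoms: none
Why: Catalytic hydrogenolysis of the three aryl benzyl ethers under neutral conditions should be much faster than cleavage of the secondary benzylic C–OH bond and touches no stereocentre.

**Compound list**
1 | eugenol (4-allyl-2-methoxyphenol) | C=CCc1ccc(O)c(OC)c1 | starting material
2 | 4-allyl-2-bromo-6-methoxyphenol | C=CCc1cc(Br)c(O)c(OC)c1 | intermediate
3 | 5-allyl-2-(benzyloxy)-1-bromo-3-methoxybenzene | C=CCc1cc(Br)c(OCc2ccccc2)c(OC)c1 | intermediate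
4 | tert-butyl 2-[5-allyl-2-(benzyloxy)-3-methoxyphenyl]acetate | C=CCc1cc(CC(=O)OC(C)(C)C)c(OCc2ccccc2)c(OC)c1 | intermediate
5 | 2-[5-allyl-2-(benzyloxy)-3-methoxyphenyl]acetic acid | C=CCc1cc(CC(=O)O)c(OCc2ccccc2)c(OC)c1 | intermediate
6 | (R)-4-benzyloxazolidin-2-one | O=C1N[C@H](Cc2ccccc2)CO1 | starting material
7 | mixed anhydride of 5 with pivalic acid (not isolated) | C=CCc1cc(CC(=O)OC(=O)C(C)(C)C)c(OCc2ccccc2)c(OC)c1 | intermediate
8 | (R)-3-{2-[5-allyl-2-(benzyloxy)-3-methoxyphenyl]acetyl}-4-benzyloxazolidin-2-one | C=CCc1cc(CC(=O)N2[C@H](Cc3ccccc3)COC2=O)c(OCc2ccccc2)c(OC)c1 | intermediate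
9 | 4-(benzyloxy)-3-methoxybenzaldehyde | O=Cc1ccc(OCc2ccccc2)c(OC)c1 | starting material
10 | O-trimethylsilyl ether of aldol adduct 11 (not isolated) | C=CCc1cc([C@H](C(=O)N2[C@H](Cc3ccccc3)COC2=O)[C@@H](O[Si](C)(C)C)c2ccc(OCc3ccccc3)c(OC)c2)c(OCc2ccccc2)c(OC)c1 | intermediate
11 | (R)-3-{(2S,3R)-2-[5-allyl-2-(benzyloxy)-3-methoxyphenyl]-3-[4-(benzyloxy)-3-methoxyphenyl]-3-hydroxypropanoyl}-4-benzyloxazolidin-2-one | C=CCc1cc([C@H](C(=O)N2[C@H](Cc3ccccc3)COC2=O)[C@@H](O)c2ccc(OCc3ccccc3)c(OC)c2)c(OCc2ccccc2)c(OC)c1 | intermediate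
12 | (1R,2R)-2-[5-allyl-2-(benzyloxy)-3-methoxyphenyl]-1-[4-(benzyloxy)-3-methoxyphenyl]propane-1,3-diol | C=CCc1cc([C@H](CO)[C@@H](O)c2ccc(OCc3ccccc3)c(OC)c2)c(OCc2ccccc2)c(OC)c1 | intermediate
13 | bis(tert-butyldimethylsilyl) ether of 12 | C=CCc1cc([C@H](CO[Si](C)(C)C(C)(C)C)[C@@H](O[Si](C)(C)C(C)(C)C)c2ccc(OCc3ccccc3)c(OC)c2)c(OCc2ccccc2)c(OC)c1 | intermediate
14 | 2,2-dichloro-3-(arylmethyl)cyclobutan-1-one from 13 (both epimers at the ring CH) | O=C1CC(Cc2cc([C@H](CO[Si](C)(C)C(C)(C)C)[C@@H](O[Si](C)(C)C(C)(C)C)c3ccc(OCc4ccccc4)c(OC)c3)c(OCc3ccccc3)c(OC)c2)C1(Cl)Cl | intermediate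
15 | 3-{3-[(1R,2R)-1,3-bis(tert-butyldimethylsilyloxy)-1-(4-benzyloxy-3-methoxyphenyl)propan-2-yl]-4-benzyloxy-5-methoxybenzyl}cyclobutan-1-one | O=C1CC(Cc2cc([C@H](CO[Si](C)(C)C(C)(C)C)[C@@H](O[Si](C)(C)C(C)(C)C)c3ccc(OCc4ccccc4)c(OC)c3)c(OCc3ccccc3)c(OC)c2)C1 | intermediate
16 | Criegee adduct of 15 with m-chloroperbenzoic acid (1-hydroxycyclobutyl 3-chloroperbenzoate, not isolated) | OC1(OOC(=O)c2cccc(Cl)c2)CC(Cc2cc([C@H](CO[Si](C)(C)C(C)(C)C)[C@@H](O[Si](C)(C)C(C)(C)C)c3ccc(OCc4ccccc4)c(OC)c3)c(OCc3ccccc3)c(OC)c2)C1 | intermediate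
17 | (R)-4-{3-[(1R,2R)-1,3-bis(tert-butyldimethylsilyloxy)-1-(4-benzyloxy-3-methoxyphenyl)propan-2-yl]-4-benzyloxy-5-methoxybenzyl}dihydrofuran-2(3H)-one | O=C1C[C@@H](Cc2cc([C@H](CO[Si](C)(C)C(C)(C)C)[C@@H](O[Si](C)(C)C(C)(C)C)c3ccc(OCc4ccccc4)c(OC)c3)c(OCc3ccccc3)c(OC)c2)CO1 | intermediate
18 | [4-(benzyloxy)-3-methoxyphenyl]methanol | OCc1ccc(OCc2ccccc2)c(OC)c1 | starting material
19 | 1-(benzyloxy)-4-(bromomethyl)-2-methoxybenzene | BrCc1ccc(OCc2ccccc2)c(OC)c1 | intermediate
20 | lithium enolate of lactone 17 (not isolated) | [Li]OC1=C[C@@H](Cc2cc([C@H](CO[Si](C)(C)C(C)(C)C)[C@@H](O[Si](C)(C)C(C)(C)C)c3ccc(OCc4ccccc4)c(OC)c3)c(OCc3ccccc3)c(OC)c2)CO1 | intermediate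
21 | (3R,4R)-3-(4-benzyloxy-3-methoxybenzyl)-4-{3-[(1R,2R)-1,3-bis(tert-butyldimethylsilyloxy)-1-(4-benzyloxy-3-methoxyphenyl)propan-2-yl]-4-benzyloxy-5-methoxybenzyl}dihydrofuran-2(3H)-one | COc1cc(C[C@H]2C(=O)OC[C@@H]2Cc2cc(OC)c(OCc3ccccc3)c([C@H](CO[Si](C)(C)C(C)(C)C)[C@@H](O[Si](C)(C)C(C)(C)C)c3ccc(OCc4ccccc4)c(OC)c3)c2)ccc1OCc1ccccc1 | intermediate
22 | (3R,4R)-3-(4-benzyloxy-3-methoxybenzyl)-4-{4-benzyloxy-3-[(1R,2R)-1-(4-benzyloxy-3-methoxyphenyl)-1,3-dihydroxypropan-2-yl]-5-methoxybenzyl}dihydrofuran-2(3H)-one | COc1cc(C[C@H]2C(=O)OC[C@@H]2Cc2cc(OC)c(OCc3ccccc3)c([C@H](CO)[C@@H](O)c3ccc(OCc4ccccc4)c(OC)c3)c2)ccc1OCc1ccccc1 | intermediate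
23 | (3R,4R)-3-(4-hydroxy-3-methoxybenzyl)-4-{4-hydroxy-3-[(1R,2R)-1,3-dihydroxy-1-(4-hydroxy-3-methoxyphenyl)propan-2-yl]-5-methoxybenzyl}dihydrofuran-2(3H)-one (CNP0109231.2) | COc1cc(C[C@H]2C(=O)OC[C@@H]2Cc2cc(OC)c(O)c([C@H](CO)[C@@H](O)c3ccc(O)c(OC)c3)c2)ccc1O | target

**Step count**
Total steps: 15. Longest linear sequence: 14 (steps 1–11 and 13–15, from eugenol); step 12 is a one-step side branch.

**Steps most likely to fail**

1. Step 11 (key step). Risk: poor discrimination between the two α-methylenes in the migration, because only a flexible arylmethyl arm differentiates them, together with possible Lewis-acid-induced loss of a silyl ether. Fallback, setting out from 15 and returning at 17: enantioselective deprotonation of 15 with a homochiral lithium amide (lithium bis(1-phenylethyl)amide, antipode chosen for the R series, Me3SiCl present, THF, −100 °C) should give the (R)-configured trimethylsilyl enol ether F1. Ozonolysis at −78 °C with NaBH4 work-up should give the (R)-4-hydroxy acid F2. Closure of F2 under Mitsunobu conditions (PPh3, diisopropyl azodicarboxylate), in which the carboxylate displaces the activated primary oxygen, returns to 17.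

2. Step 6. Risk: erosion of anti selectivity by reversible aldolisation or epimerisation at the acidic benzylic α-carbon before silyl trapping, and sluggish addition to the electron-rich aldehyde. Fallback, setting out from 5 (with 9) and returning at 12: an Ivanov reaction (i-PrMgCl, 2 equiv, THF, then 9, equilibrating conditions) should give the racemic anti hydroxy acid F3, purified by crystallisation. Preparative chromatography on a chiral stationary phase should give the (2S,3R)-hydroxy acid F4, with the (2R,3S)-hydroxy acid F5 set aside. Reduction of F4 with LiAlH4 in THF returns to 12.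

3. Step 3. Risk: alkene migration into conjugation through palladium hydride species and protodebromination, competing with slow oxidative addition into the hindered, electron-rich C–Br bond. Fallback, setting out from 3 and returning at 5 (bypassing 4): bromine–lithium exchange (n-BuLi, THF, −78 °C) and opening of ethylene oxide with BF3·OEt2 should give 2-[5-allyl-2-(benzyloxy)-3-methoxyphenyl]ethanol F6. Oxidation of the primary alcohol with TEMPO/PhI(OAc)2 in aqueous MeCN returns to 5.

Further compounds
F1 | step 11 | (R)-configured 1-(trimethylsilyloxy)cyclobut-1-ene from 15 (silyl enol ether, ring CH bearing the arylmethyl arm is R) | C[Si](C)(C)OC1=C[C@H](Cc2cc([C@H](CO[Si](C)(C)C(C)(C)C)[C@@H](O[Si](C)(C)C(C)(C)C)c3ccc(OCc4ccccc4)c(OC)c3)c(OCc3ccccc3)c(OC)c2)C1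
F2 | step 11 | (R)-4-hydroxy-3-{3-[(1R,2R)-1,3-bis(tert-butyldimethylsilyloxy)-1-(4-benzyloxy-3-methoxyphenyl)propan-2-yl]-4-benzyloxy-5-methoxybenzyl}butanoic acid | OC(=O)C[C@@H](Cc1cc([C@H](CO[Si](C)(C)C(C)(C)C)[C@@H](O[Si](C)(C)C(C)(C)C)c2ccc(OCc3ccccc3)c(OC)c2)c(OCc2ccccc2)c(OC)c1)CO
F3 | step 6 | racemic anti-2-[5-allyl-2-(benzyloxy)-3-methoxyphenyl]-3-[4-(benzyloxy)-3-methoxyphenyl]-3-hydroxypropanoic acid (both antipodes written) | OC(=O)[C@@H](c1cc(CC=C)cc(OC)c1OCc1ccccc1)[C@@H](O)c1ccc(OCc2ccccc2)c(OC)c1.OC(=O)[C@H](c1cc(CC=C)cc(OC)c1OCc1ccccc1)[C@H](O)c1ccc(OCc2ccccc2)c(OC)c1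
F4 | step 6 | (2S,3R)-2-[5-allyl-2-(benzyloxy)-3-methoxyphenyl]-3-[4-(benzyloxy)-3-methoxyphenyl]-3-hydroxypropanoic acid | OC(=O)[C@@H](c1cc(CC=C)cc(OC)c1OCc1ccccc1)[C@@H](O)c1ccc(OCc2ccccc2)c(OC)c1
F5 | step 6 | (2R,3S)-2-[5-allyl-2-(benzyloxy)-3-methoxyphenyl]-3-[4-(benzyloxy)-3-methoxyphenyl]-3-hydroxypropanoic acid (antipode set aside) | OC(=O)[C@H](c1cc(CC=C)cc(OC)c1OCc1ccccc1)[C@H](O)c1ccc(OCc2ccccc2)c(OC)c1
F6 | step 3 | 2-[5-allyl-2-(benzyloxy)-3-methoxyphenyl]ethanol | OCCc1cc(CC=C)cc(OC)c1OCc1ccccc1
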